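**Retrosynthetic overview**

- The target is reached by global ether cleavage of a protected (2R,3S,2'R)-biflavanone. That compound comes from two successive palladium/pyridine-oxazoline conjugate arylations of a 3,8'-bis-chromone: first C2' of unit A, then C2 of unit B, with C3 settling trans by equilibration.
- The pyranone of unit A is closed last (acetyl at C4a', enaminone, O1'–C2' closure) on a 3-arylchromone.
- The benzo ring of unit A is built by a Danheiser benzannulation of a chromon-3-yl siloxyalkyne with 3-ethoxycyclobutenone: C8'–C8a' and C6'–C7' form in the ketene [2+2] step, and the ring closes by 6π electrocyclization at C8a'–C4a'.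
- The siloxyalkyne comes from a 3-iodochromone (pyranone of unit B, made first) derived from phloroacetophenone. Ring order: pyranone B, benzo ring A, pyranone A.
- Feature on which the strategy rests: C8' of unit A is an aromatic carbon flanked by the oxygen-bearing C7' and C8a' and bonded to C3 of unit B. It enters as an alkyne carbon already attached to C3, so this crowded bond is never made by coupling.

Key step: step 6

Remark on the chemistry: unprimed locants belong to unit B (catechol flavanone) and primed locants to unit A (4-hydroxyphenyl flavanone). The C3–C8' bond is assumed to rotate freely enough that only C2, C3 and C2' need to be controlled.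

**Route**

Step 1
Reactants: 1 1-(2,4,6-trihydroxyphenyl)ethan-1-one (phloroacetophenone)
Product: 2 1-[2,4-bis(benzyloxy)-6-hydroxyphenyl]ethan-1-one
Conditions: BnBr (2.1 equiv), K2CO3, DMF, 0 °C → rt
Reagents that add atoms: benzyl bromide, BrCc1ccccc1
Why: Williamson etherification in which the hydroxyl hydrogen-bonded to the acetyl carbonyl is the least reactive and stays free, as needed for the later pyranone closure.

Step 2
Reactants: 2 1-[2,4-bis(benzyloxy)-6-hydroxyphenyl]ethan-1-one
Product: 4 5,7-bis(benzyloxy)-3-iodo-4H-chromen-4-one, via enaminone 3 (not isolated)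
Conditions: Me2NCH(OMe)2, toluene, 95 °C; evaporate; then I2, CHCl3, rt
Reagents that add atoms: N,N-dimethylformamide dimethyl acetal, COC(OC)N(C)C; iodine, II
Why: Enaminone formation at the methyl ketone, then iodination of the enaminone α-carbon and ring closure by the phenol with loss of dimethylamine, is the standard iodine-mediated synthesis of 3-iodochromones.

Step 3
Reactants: 4 5,7-bis(benzyloxy)-3-iodo-4H-chromen-4-one; 5 ethynyltrimethylsilane
Product: 6 5,7-bis(benzyloxy)-3-[(trimethylsilyl)ethynyl]-4H-chromen-4-one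
Conditions: PdCl2(PPh3)2 (3 mol%), CuI (6 mol%), Et3N, THF, rt
Reagents that add atoms: none
Why: Sonogashira coupling of the vinylic iodide (oxidative addition to zerovalent palladium, copper acetylide transmetalation) is routine for 3-iodochromones, and a tertiary amine base avoids opening of the pyranone.

Step 4
Reactants: 6 5,7-bis(benzyloxy)-3-[(trimethylsilyl)ethynyl]-4H-chromen-4-one
Product: 7 5,7-bis(benzyloxy)-3-ethynyl-4H-chromen-4-one
Conditions: Bu4NF, AcOH, THF, 0 °C
Reagents that add atoms: none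
Why: Fluoride protodesilylation of the alkynylsilane, buffered with acetic acid so that no basic nucleophile adds to C2 of the chromone.

Step 5
Reactants: 7 5,7-bis(benzyloxy)-3-ethynyl-4H-chromen-4-one
Product: 10 5,7-bis(benzyloxy)-3-{[(triisopropylsilyl)oxy]ethynyl}-4H-chromen-4-one, via lithium acetylide 8 (not isolated), via lithium ynolate 9 (not isolated)
Conditions: t-BuOOH (in decane), LiN(SiMe3)2 (2.2 equiv), THF, −78 → 0 °C; then i-Pr3SiOSO2CF3, −78 °C → rt; rapid filtration through Et3N-washed silica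
Reagents that add atoms: tert-butyl hydroperoxide, CC(C)(C)OO; triisopropylsilyl trifluoromethanesulfonate, CC(C)[Si](C(C)C)(C(C)C)OS(=O)(=O)C(F)(F)F
Why: Oxidation of a lithium acetylide to the ynolate by electrophilic oxygen transfer from lithium tert-butyl peroxide, followed by O-silylation with the bulky silyl triflate, is the standard route from terminal alkynes to triisopropylsiloxyalkynes; the hindered amide base and low temperature are chosen to spare the doubly alkoxy-deactivated chromone.

Step 6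
Reactants: 10 5,7-bis(benzyloxy)-3-{[(triisopropylsilyl)oxy]ethynyl}-4H-chromen-4-one; 11 3-ethoxycyclobut-2-en-1-one
Product: 16 5,7-bis(benzyloxy)-3-{4-ethoxy-2-hydroxy-6-[(triisopropylsilyl)oxy]phenyl}-4H-chromen-4-one, via vinylketene 12 (not isolated), via vinylcyclobutenone 13 (not isolated), via dienylketene 14 (not isolated), via cyclohexadienone 15 (not isolated)
Conditions: toluene (0.1 M), 80 → 105 °C, sealed tube, 11 (1.5 equiv) added in portions
Reagents that add atoms: none
Why: Danheiser benzannulation: 11 opens by 4π electrocyclic cleavage to vinylketene 12, whose ketene C=C adds across the siloxyalkyne in a [2+2] cycloaddition, the chromone-bearing alkyne carbon (future C8') bonding to the ketene carbonyl carbon (future C8a') and the siloxy carbon (C7') to the ketene α-carbon (C6'); 13 then opens to dienylketene 14, which closes the benzo ring of unit A by 6π electrocyclization (bond C8a'–C4a') and tautomerizes from 15 to the phenol. The closest known reaction type is the benzannulation of alkyl- and aryl-substituted cyclobutenones with triisopropylsiloxyalkynes to resorcinol monosilyl ethers; the 3-alkoxy group on the cyclobutenone and the chromonyl group on the alkyne are untested substituents within that class. No stereocentre is formed. The step needs the regiochemistry of the ketene–alkyne addition, which the siloxy donor fixes by making the chromone-bearing carbon the nucleophilic terminus, and it needs the alkyne to outcompete the C2=C3 bond of the chromone, which should hold because that push–pull (vinylogous ester) alkene is a much poorer ketenophile. The ring is formed with its three oxygens in place (C8a'–OH, C7'–O-silyl, C5'–O-ethyl) and the C3–C8' bond is carried in from the alkyne.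

Step 7
Reactants: 16 5,7-bis(benzyloxy)-3-{4-ethoxy-2-hydroxy-6-[(triisopropylsilyl)oxy]phenyl}-4H-chromen-4-one
Product: 17 5,7-bis(benzyloxy)-3-(4-ethoxy-2,6-dihydroxyphenyl)-4H-chromen-4-one
Conditions: Bu4NF, AcOH, THF, 0 °C
Reagents that add atoms: none
Why: Fluoride cleavage of the aryl silyl ether gives a resorcinol whose two free ring positions (C4a' and C6') are equivalent by symmetry, so the following acylation has no regiochemical issue.

Step 8
Reactants: 17 5,7-bis(benzyloxy)-3-(4-ethoxy-2,6-dihydroxyphenyl)-4H-chromen-4-one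
Product: 18 3-(3-acetyl-4-ethoxy-2,6-dihydroxyphenyl)-5,7-bis(benzyloxy)-4H-chromen-4-one
Conditions: Ac2O, BF3·OEt2, CH2Cl2, 0 °C → rt; then NaHCO3, MeOH–H2O
Reagents that add atoms: acetic anhydride, CC(=O)OC(C)=O
Why: Friedel–Crafts (Fries-type) C-acetylation of a phloroglucinol-type ring should stop at the mono-ketone as its BF2 chelate, while the benzo ring of unit B is deactivated by its Lewis-acid-bound carbonyl; the acetyl group lands on C4a', ortho to the C8a' hydroxyl.

Step 9
Reactants: 18 3-(3-acetyl-4-ethoxy-2,6-dihydroxyphenyl)-5,7-bis(benzyloxy)-4H-chromen-4-one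
Product: 19 3-[3-acetyl-6-(benzyloxy)-4-ethoxy-2-hydroxyphenyl]-5,7-bis(benzyloxy)-4H-chromen-4-one
Conditions: BnBr (1.05 equiv), K2CO3, acetone, 50 °C
Reagents that add atoms: benzyl bromide, BrCc1ccccc1
Why: Williamson etherification of the more acidic C7' hydroxyl para to the acetyl group, leaving the C8a' hydroxyl hydrogen-bonded to the acetyl carbonyl free, as in the selective 4-O-alkylation of 2,4-dihydroxyacetophenones.

Step 10
Reactants: 19 3-[3-acetyl-6-(benzyloxy)-4-ethoxy-2-hydroxyphenyl]-5,7-bis(benzyloxy)-4H-chromen-4-one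
Product: 21 5,7-bis(benzyloxy)-3-[7-(benzyloxy)-5-ethoxy-4-oxo-4H-chromen-8-yl]-4H-chromen-4-one (bis-chromone), via enaminone 20 (not isolated)
Conditions: Me2NCH(OMe)2, toluene, 95 °C; evaporate; then conc. HCl, CH2Cl2, rt
Reagents that add atoms: N,N-dimethylformamide dimethyl acetal, COC(OC)N(C)C
Why: Enaminone formation at the acetyl methyl and acid-promoted addition–elimination by the C8a' hydroxyl close the pyranone of unit A (bond O1'–C2'), the standard chromone synthesis from 2-hydroxyacetophenones.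

Step 11
Reactants: 21 bis-chromone; 22 [4-(benzyloxy)phenyl]boronic acid
Product: 23 5,7-bis(benzyloxy)-3-{(2R)-7-(benzyloxy)-2-[4-(benzyloxy)phenyl]-5-ethoxy-4-oxochroman-8-yl}-4H-chromen-4-one
Conditions: 22 (2 equiv), Pd(OCOCF3)2 (5 mol%), (S)-4-tert-butyl-2-(pyridin-2-yl)-4,5-dihydrooxazole (6 mol%), NH4PF6, H2O, ClCH2CH2Cl, 60 °C
Reagents that add atoms: none
Why: Enantioselective conjugate addition of an arylboronic acid to a chromone under divalent-palladium/pyridine-oxazoline catalysis is a known flavanone synthesis; only the 3'-unsubstituted pyranone of unit A is a competent acceptor, and the (S)-ligand is expected, by analogy with parent chromones, to deliver the aryl group to the Si face of C2' and set (2'R) before water protonates the palladium enolate.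

Step 12
Reactants: 23 5,7-bis(benzyloxy)-3-{(2R)-7-(benzyloxy)-2-[4-(benzyloxy)phenyl]-5-ethoxy-4-oxochroman-8-yl}-4H-chromen-4-one; 24 [3,4-bis(benzyloxy)phenyl]boronic acid
Product: 25 (2R,3S)-5,7-bis(benzyloxy)-3-{(2R)-7-(benzyloxy)-2-[4-(benzyloxy)phenyl]-5-ethoxy-4-oxochroman-8-yl}-2-[3,4-bis(benzyloxy)phenyl]chroman-4-one (2,3-trans)
Conditions: 24 (3 equiv, in portions), Pd(OCOCF3)2 (15 mol%), (S)-4-tert-butyl-2-(pyridin-2-yl)-4,5-dihydrooxazole (18 mol%), NH4PF6, H2O, ClCH2CH2Cl, 70 °C; then pyridinium p-toluenesulfonate (cat.), CHCl3, 40 °C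
Reagents that add atoms: none
Why: Proposed new method: the arylpalladium cation formed from 24 by transmetalation should insert the C2=C3 bond of the 3-arylchromone with the aryl group going to C2 (both the enone β-carbon and the oxygen-bearing carbon of the enol ether, so the two polarizations agree), palladium arriving at the substituted C3 and slipping to the oxygen-bound enolate that water protonates; the closest known reaction type is the same divalent-palladium/pyridine-oxazoline conjugate arylation on 3-unsubstituted chromones and on β,β-disubstituted cyclic enones, where insertion into trisubstituted alkenes is established but an α-aryl substituent is not; C2 (R) is set by the ligand, which should direct the aryl group to the Si face as in step 11, and C3 (S) is set by acid-catalysed equilibration of the readily enolized α-aryl ketone to the 2,3-trans diequatorial isomer.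

Step 13
Reactants: 25 protected (2R,3S,2'R)-biflavanone
Product: 26 (2R,3S)-2-(3,4-dihydroxyphenyl)-3-[(2R)-5,7-dihydroxy-2-(4-hydroxyphenyl)-4-oxochroman-8-yl]-5,7-dihydroxychroman-4-one (target)
Conditions: BCl3 (1 M in CH2Cl2, excess), C6HMe5 (excess), CH2Cl2, −78 → 0 °C, then rt until the ethyl ether is consumed; MeOH quench
Reagents that add atoms: none
Why: BCl3 with pentamethylbenzene as a non-Lewis-basic benzyl-cation scavenger is a known low-temperature cleavage of aryl benzyl ethers that prevents C-benzylation of the phloroglucinol rings, and the 5'-ethyl ether falls by the known chelation-assisted dealkylation of alkoxy groups peri to a carbonyl; no stereocentre is touched.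

**Compound list**

1 | 1-(2,4,6-trihydroxyphenyl)ethan-1-one | CC(=O)c1c(O)cc(O)cc1O | starting material
2 | 1-[2,4-bis(benzyloxy)-6-hydroxyphenyl]ethan-1-one | CC(=O)c1c(O)cc(OCc2ccccc2)cc1OCc1ccccc1 | intermediate
3 | (E)-1-[2,4-bis(benzyloxy)-6-hydroxyphenyl]-3-(dimethylamino)prop-2-en-1-one | CN(C)/C=C/C(=O)c1c(O)cc(OCc2ccccc2)cc1OCc1ccccc1 | intermediate
4 | 5,7-bis(benzyloxy)-3-iodo-4H-chromen-4-one | IC1=COc2cc(OCc3ccccc3)cc(OCc3ccccc3)c2C1=O | intermediate
5 | ethynyltrimethylsilane | C#C[Si](C)(C)C | starting material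
6 | 5,7-bis(benzyloxy)-3-[(trimethylsilyl)ethynyl]-4H-chromen-4-one | C[Si](C)(C)C#CC1=COc2cc(OCc3ccccc3)cc(OCc3ccccc3)c2C1=O | intermediate
7 | 5,7-bis(benzyloxy)-3-ethynyl-4H-chromen-4-one | C#CC1=COc2cc(OCc3ccccc3)cc(OCc3ccccc3)c2C1=O | intermediate
8 | lithium acetylide of 7 | [Li]C#CC1=COc2cc(OCc3ccccc3)cc(OCc3ccccc3)c2C1=O | intermediate
9 | lithium 2-[5,7-bis(benzyloxy)-4-oxo-4H-chromen-3-yl]ethyn-1-olate | [Li]OC#CC1=COc2cc(OCc3ccccc3)cc(OCc3ccccc3)c2C1=O | intermediate
10 | 5,7-bis(benzyloxy)-3-{[(triisopropylsilyl)oxy]ethynyl}-4H-chromen-4-one | CC(C)[Si](OC#CC1=COc2cc(OCc3ccccc3)cc(OCc3ccccc3)c2C1=O)(C(C)C)C(C)C | intermediate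
11 | 3-ethoxycyclobut-2-en-1-one | CCOC1=CC(=O)C1 | starting material
12 | 3-ethoxybuta-1,3-dien-1-one (vinylketene) | CCOC(=C)C=C=O | intermediate
13 | 2-[5,7-bis(benzyloxy)-4-oxo-4H-chromen-3-yl]-4-(1-ethoxyvinyl)-3-[(triisopropylsilyl)oxy]cyclobut-2-en-1-one | CCOC(=C)C1C(=O)C(C2=COc3cc(OCc4ccccc4)cc(OCc4ccccc4)c3C2=O)=C1O[Si](C(C)C)(C(C)C)C(C)C | intermediate
14 | (3E)-2-[5,7-bis(benzyloxy)-4-oxo-4H-chromen-3-yl]-5-ethoxy-3-[(triisopropylsilyl)oxy]hexa-1,3,5-trien-1-one (dienylketene, vinyl cis to the ketene carbon) | CCOC(=C)/C=C(/O[Si](C(C)C)(C(C)C)C(C)C)C(=C=O)C1=COc2cc(OCc3ccccc3)cc(OCc3ccccc3)c2C1=O | intermediate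
15 | 2-[5,7-bis(benzyloxy)-4-oxo-4H-chromen-3-yl]-5-ethoxy-3-[(triisopropylsilyl)oxy]cyclohexa-2,4-dien-1-one | CCOC1=CC(O[Si](C(C)C)(C(C)C)C(C)C)=C(C2=COc3cc(OCc4ccccc4)cc(OCc4ccccc4)c3C2=O)C(=O)C1 | intermediate
16 | 5,7-bis(benzyloxy)-3-{4-ethoxy-2-hydroxy-6-[(triisopropylsilyl)oxy]phenyl}-4H-chromen-4-one | Oc1cc(OCC)cc(O[Si](C(C)C)(C(C)C)C(C)C)c1C1=COc2cc(OCc3ccccc3)cc(OCc3ccccc3)c2C1=O | intermediate
17 | 5,7-bis(benzyloxy)-3-(4-ethoxy-2,6-dihydroxyphenyl)-4H-chromen-4-one | Oc1cc(OCC)cc(O)c1C1=COc2cc(OCc3ccccc3)cc(OCc3ccccc3)c2C1=O | intermediate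
18 | 3-(3-acetyl-4-ethoxy-2,6-dihydroxyphenyl)-5,7-bis(benzyloxy)-4H-chromen-4-one | CC(=O)c1c(O)c(C2=COc3cc(OCc4ccccc4)cc(OCc4ccccc4)c3C2=O)c(O)cc1OCC | intermediate
19 | 3-[3-acetyl-6-(benzyloxy)-4-ethoxy-2-hydroxyphenyl]-5,7-bis(benzyloxy)-4H-chromen-4-one | CC(=O)c1c(O)c(C2=COc3cc(OCc4ccccc4)cc(OCc4ccccc4)c3C2=O)c(OCc2ccccc2)cc1OCC | intermediate
20 | (E)-enaminone of 19 (3-(dimethylamino)prop-2-enoyl in place of acetyl) | CN(C)/C=C/C(=O)c1c(O)c(C2=COc3cc(OCc4ccccc4)cc(OCc4ccccc4)c3C2=O)c(OCc2ccccc2)cc1OCC | intermediate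
21 | 5,7-bis(benzyloxy)-3-[7-(benzyloxy)-5-ethoxy-4-oxo-4H-chromen-8-yl]-4H-chromen-4-one | O=C1C=COc2c1c(OCC)cc(OCc1ccccc1)c2C1=COc2cc(OCc3ccccc3)cc(OCc3ccccc3)c2C1=O | intermediate
22 | [4-(benzyloxy)phenyl]boronic acid | OB(O)c1ccc(OCc2ccccc2)cc1 | starting material
23 | 5,7-bis(benzyloxy)-3-{(2R)-7-(benzyloxy)-2-[4-(benzyloxy)phenyl]-5-ethoxy-4-oxochroman-8-yl}-4H-chromen-4-one | O=C1C[C@H](c2ccc(OCc3ccccc3)cc2)Oc2c1c(OCC)cc(OCc1ccccc1)c2C1=COc2cc(OCc3ccccc3)cc(OCc3ccccc3)c2C1=O | intermediate
24 | [3,4-bis(benzyloxy)phenyl]boronic acid | OB(O)c1ccc(OCc2ccccc2)c(OCc2ccccc2)c1 | starting material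
25 | (2R,3S)-5,7-bis(benzyloxy)-3-{(2R)-7-(benzyloxy)-2-[4-(benzyloxy)phenyl]-5-ethoxy-4-oxochroman-8-yl}-2-[3,4-bis(benzyloxy)phenyl]chroman-4-one | O=C1C[C@H](c2ccc(OCc3ccccc3)cc2)Oc2c1c(OCC)cc(OCc1ccccc1)c2[C@@H]1C(=O)c2c(OCc3ccccc3)cc(OCc3ccccc3)cc2O[C@H]1c1ccc(OCc2ccccc2)c(OCc2ccccc2)c1 | intermediate
26 | (2R,3S)-2-(3,4-dihydroxyphenyl)-3-[(2R)-5,7-dihydroxy-2-(4-hydroxyphenyl)-4-oxochroman-8-yl]-5,7-dihydroxychroman-4-one | O=C1C[C@H](c2ccc(O)cc2)Oc2c1c(O)cc(O)c2[C@@H]1C(=O)c2c(O)cc(O)cc2O[C@H]1c1ccc(O)c(O)c1 | target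

**Step count**

Total step count: 13. Longest linear sequence: 13 steps (from 1; compounds 5, 11, 22 and 24 are purchased).

**Steps most likely to fail**

Step 12 (proposed new method). Insertion of the arylpalladium species into the α-aryl-substituted, electron-rich enone of unit B may be too slow, so that protodeboronation and homocoupling of 24 consume the reagent, or the facial selectivity may be poor. The fallback sets out from 19 and comes back at 25, using established reactions only and giving up enantiocontrol at C2 of unit B.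
- Aqueous KOH in ethanol opens the pyranone of unit B in 19 by hydroxide addition at C2 and loss of formate, giving the deoxybenzoin 1-[2,4-bis(benzyloxy)-6-hydroxyphenyl]-2-[3-acetyl-6-(benzyloxy)-4-ethoxy-2-hydroxyphenyl]ethan-1-one F1.
- Condensation of F1 with 3,4-bis(benzyloxy)benzaldehyde and piperidine in refluxing ethanol passes through the α-aryl chalcone F2 and closes by 6-endo oxa-Michael addition to the racemic 2,3-trans-2,3-diarylchroman-4-one F3, trans by thermodynamic control.
- The conditions of step 10 convert the acetyl group of F3, through the enaminone F4, into the racemic unit A chromone F5.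
- The conditions of step 11 with 22 set (2'R) and give 25 together with its (2S,3R,2'R) diastereomer F6, and the two are separated by chromatography.

Step 6 (key step). Ring opening of the vinylogous ester 11 may need temperatures at which the siloxyalkyne rearranges by 1,3-silyl shift to a silylketene, or the vinylketene may oligomerize or acylate the product phenol faster than it adds to the alkyne. The fallback sets out from 10 and comes back at 16; it keeps the ring synthesis but generates vinylketene 12 at room temperature by Wolff rearrangement, the photochemical variant of the same benzannulation.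
- 3-Ethoxybut-3-en-2-one F7 is made from α-lithiated ethyl vinyl ether and N-methoxy-N-methylacetamide.
- F7 is trifluoroacetylated (LiN(SiMe3)2, CF3CO2CH2CF3, THF, −78 °C) to the diketone 5-ethoxy-1,1,1-trifluorohex-5-ene-2,4-dione F8, which is not isolated and is treated with MeSO2N3 and Et3N to give 1-diazo-3-ethoxybut-3-en-2-one F9.
- Irradiation of F9 with 10 at 365 nm in ClCH2CH2Cl at room temperature, followed by warming to 80 °C, leads through 12, 13, 14 and 15 to 16.

Step 5. The acetylide or the peroxide may add to C2 or C4 of the chromone, or the ynolate may be silylated on carbon, so that 10 cannot be obtained. The fallback sets out from 4 and comes back at 17; it gives up the ring synthesis and makes the C3–C8' bond by a hindered cross-coupling, which the main route is designed to avoid.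
- Phloroglucinol is mono-etherified (EtOH, HCl) to 5-ethoxybenzene-1,3-diol F10 and protected (MeOCH2Cl, i-Pr2NEt) as 1-ethoxy-3,5-bis(methoxymethoxy)benzene F11.
- Lithiation of F11 between the two acetal oxygens (n-BuLi, THF, 0 °C) gives the aryllithium F12, which is trapped with 2-isopropoxy-4,4,5,5-tetramethyl-1,3,2-dioxaborolane to give 2-[4-ethoxy-2,6-bis(methoxymethoxy)phenyl]-4,4,5,5-tetramethyl-1,3,2-dioxaborolane F13.
- Suzuki–Miyaura coupling of F13 with 4 (Pd(OAc)2, 2-dicyclohexylphosphino-2',6'-dimethoxybiphenyl, K3PO4, toluene–H2O, 80 °C) gives 5,7-bis(benzyloxy)-3-[4-ethoxy-2,6-bis(methoxymethoxy)phenyl]-4H-chromen-4-one F14.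
- HCl in methanol at 40 °C removes both acetals and gives 17.

**Further compounds**

F1 | step 12 | 1-[2,4-bis(benzyloxy)-6-hydroxyphenyl]-2-[3-acetyl-6-(benzyloxy)-4-ethoxy-2-hydroxyphenyl]ethan-1-one | CC(=O)c1c(O)c(CC(=O)c2c(O)cc(OCc3ccccc3)cc2OCc2ccccc2)c(OCc2ccccc2)cc1OCC
F2 | step 12 | α-aryl chalcone from F1 and 3,4-bis(benzyloxy)benzaldehyde (alkene geometry not defined, not isolated) | CC(=O)c1c(O)c(C(=Cc2ccc(OCc3ccccc3)c(OCc3ccccc3)c2)C(=O)c2c(O)cc(OCc3ccccc3)cc2OCc2ccccc2)c(OCc2ccccc2)cc1OCC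
F3 | step 12 | racemic trans-3-[3-acetyl-6-(benzyloxy)-4-ethoxy-2-hydroxyphenyl]-5,7-bis(benzyloxy)-2-[3,4-bis(benzyloxy)phenyl]chroman-4-one (one enantiomer drawn) | CC(=O)c1c(O)c([C@@H]2C(=O)c3c(OCc4ccccc4)cc(OCc4ccccc4)cc3O[C@H]2c2ccc(OCc3ccccc3)c(OCc3ccccc3)c2)c(OCc2ccccc2)cc1OCC
F4 | step 12 | (E)-enaminone of F3 (racemic, one enantiomer drawn, not isolated) | CN(C)/C=C/C(=O)c1c(O)c([C@@H]2C(=O)c3c(OCc4ccccc4)cc(OCc4ccccc4)cc3O[C@H]2c2ccc(OCc3ccccc3)c(OCc3ccccc3)c2)c(OCc2ccccc2)cc1OCC
F5 | step 12 | racemic trans-5,7-bis(benzyloxy)-3-[7-(benzyloxy)-5-ethoxy-4-oxo-4H-chromen-8-yl]-2-[3,4-bis(benzyloxy)phenyl]chroman-4-one (one enantiomer drawn) | O=C1C=COc2c1c(OCC)cc(OCc1ccccc1)c2[C@@H]1C(=O)c2c(OCc3ccccc3)cc(OCc3ccccc3)cc2O[C@H]1c1ccc(OCc2ccccc2)c(OCc2ccccc2)c1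
F6 | step 12 | (2S,3R,2'R) diastereomer of 25 | O=C1C[C@H](c2ccc(OCc3ccccc3)cc2)Oc2c1c(OCC)cc(OCc1ccccc1)c2[C@H]1C(=O)c2c(OCc3ccccc3)cc(OCc3ccccc3)cc2O[C@@H]1c1ccc(OCc2ccccc2)c(OCc2ccccc2)c1
F7 | step 6 | 3-ethoxybut-3-en-2-one | C=C(OCC)C(C)=O
F8 | step 6 | 5-ethoxy-1,1,1-trifluorohex-5-ene-2,4-dione (not isolated) | C=C(OCC)C(=O)CC(=O)C(F)(F)F
F9 | step 6 | 1-diazo-3-ethoxybut-3-en-2-one | C=C(OCC)C(=O)C=[N+]=[N-]
F10 | step 5 | 5-ethoxybenzene-1,3-diol | CCOc1cc(O)cc(O)c1
F11 | step 5 | 1-ethoxy-3,5-bis(methoxymethoxy)benzene | CCOc1cc(OCOC)cc(OCOC)c1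
F12 | step 5 | [4-ethoxy-2,6-bis(methoxymethoxy)phenyl]lithium (not isolated) | CCOc1cc(OCOC)c([Li])c(OCOC)c1
F13 | step 5 | 2-[4-ethoxy-2,6-bis(methoxymethoxy)phenyl]-4,4,5,5-tetramethyl-1,3,2-dioxaborolane | CCOc1cc(OCOC)c(B2OC(C)(C)C(C)(C)O2)c(OCOC)c1
F14 | step 5 | 5,7-bis(benzyloxy)-3-[4-ethoxy-2,6-bis(methoxymethoxy)phenyl]-4H-chromen-4-one | CCOc1cc(OCOC)c(C2=COc3cc(OCc4ccccc4)cc(OCc4ccccc4)c3C2=O)c(OCOC)c1
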